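## The problem

The target 26 is a benzophenone in which a 3-hydroxyphenyl ring (ring B) is joined through a ketone to C6 of a 2,2-dimethyl-2H-chromene. The benzene ring of the chromene (ring A) has no hydrogen left: it carries the pyran oxygen on C8a, a prenyl group on C8, hydroxyls on C7 and C5, the aroyl group on C6 and the styrenic carbon C4 on C4a. There is no stereocenter, so the difficulty is purely regiochemical. A 1,3,5-trioxygenated benzene must receive three different carbon substituents and two kinds of oxygen (two phenols, one cyclic ether) without positional ambiguity, and direct prenylation, chromenylation or acylation of such a ring distinguishes its positions poorly. The prenyl group next to the C7 hydroxyl cyclises to a chroman under strong acid, the two double bonds forbid hydrogenolysis and Lewis-acid Friedel–Crafts chemistry, and the free polyphenol is easily oxidised. The feature that invites a benzannulation is that the oxygens of ring A sit on alternate carbons (C5, C7, C8a) with the prenyl carbon C8 between two of them. A vinylketene and an ynol ether produce exactly this pattern: the ketene carbonyl becomes the C8a hydroxyl, the ynol ether oxygen ends on C5, and the cyclobutenone supplies the C7 oxygen and the C8 prenyl group. The resulting phenol has one free hydroxyl (C8a) with one free ortho carbon (C4a) for the pyran, and one further C–H (C6) between two oxygens for directed metalation.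

## Retrosynthesis

Ketone, C6–C(carbonyl). Target 26 is traced to its tris(methoxymethyl) ether 25, and 25 is cut between C6 and the carbonyl carbon into chromene 19 and Weinreb amide 22. The neighbouring cut, carbonyl–C1' of ring B, would need a carboxylic acid derivative on the crowded C6 and a ring-B organometallic. An electrophilic aroylation of the free diphenol 18 would put a Lewis acid next to the prenyl and chromene double bonds. The chosen cut uses the fact that C6–H is the only aromatic hydrogen of 19 and lies between two acetal oxygens, so lithiation to 23 has no regiochemical choice. 19 is simpler than 25 by the whole of ring B and the carbonyl. The forward reaction must stop at the ketone (hence amide 22 and its adduct 24), and the acetals must later come off under acid mild enough for the prenyl group.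

Ring B piece. Amide 22 is cut at the amide C–N bond to ester 21, and 21 at the acetal O–CH2 bond to commercial 20. Nothing is asked beyond base-stable protection of the phenol.

Protecting-group change, 19 from 18 from 17. No skeletal bond is cut. The silyl ethers of 17 are what the benzannulation delivers, but they direct lithiation poorly and can migrate to an ortho-lithiated carbon. They are therefore exchanged, through diol 18, for acetals that direct strongly.

Pyran ring, O1–C2 and C4–C4a. Chromene 17 is cut into phenol 13 and enal 14. Closing the pyran at this stage, rather than after the ketone is in place, means that 13 offers one free hydroxyl and one free ortho carbon, so the annulation cannot go elsewhere. An aryl propargyl ether route would make the same ring in two steps instead of one. 13 is simpler than 17 by one ring. The forward reaction must generate and close an ortho-quinone methide (16) without acid strong enough to touch the silyl ethers or the prenyl group.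

Ring A, C4a–C8a, C5–C6 and C8–C8a (key step). Phenol 13 is cut into cyclobutenone 8 and ynol ether 4. The neighbouring cuts, at the prenyl–C8 bond or at the O–Si bonds of a preformed trioxygenated benzene, would have to tell apart equivalent or nearly equivalent ring positions. Here each ring atom comes from a defined atom of two small precursors. 13 is a pentasubstituted benzene, whereas 8 is a four-membered ring and 4 a two-carbon alkyne. The forward reaction needs only the normal polarity of a ketene–ynol ether cycloaddition and tolerance of heat.

Cyclobutenone, C1–C2 and C3–C4 of 8. The ring is cut into ketene 7 and the same ynol ether 4, so one alkyne serves twice. 7 comes from acid chloride 6 and 6 from commercial acid 5. Alkylation of a preformed 3-oxygenated cyclobutenone would place the prenyl group on C2, the wrong carbon. The cycloaddition must beat ketene dimerisation.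

Ynol ether, O–Si bond of 4. Compound 4 is cut to ynolate 3 and silyl triflate 2, and 3 is traced to dibromo ester 1 by loss of both bromines and the ethoxy group. The forward reaction needs O-selective silylation of an ambident ynolate, which the bulk of 2 favours.

## Roads not taken

Alternative 1: The ketone is cut on both sides of the carbonyl carbon. In the forward direction the C6 aryl iodide A2, carbon monoxide A4 and the ring-B boronic acid A3 would be joined by a palladium-catalysed carbonylative Suzuki–Miyaura coupling. The product is the tris(methoxymethyl) ether A1, which is the same compound as 25.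
- Merits: three components are joined in one operation under neutral conditions that leave acetals, prenyl and chromene alone. The ring-B partner is shelf-stable and easily varied.
- Weak points: A2 is an electron-rich aryl iodide with both ortho positions occupied. That is the case in which oxidative addition and insertion of A4 are slowest and direct biaryl coupling without A4 competes. A2 also has to be made from 19, most simply through the very aryllithium 23 that the chosen plan acylates directly. The alternative offers nothing for the assembly of ring A, which is the harder half of the problem.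
- Comparison: as a ketone synthesis alternative 1 is the more tolerant of functional groups. The chosen plan sets against it one step fewer, no toxic gas and the same intermediate 25.

Alternative 2: Ring A is cut at C6–C7 and traced to a polyketide-like chain. The pyrone A6 would be opened by a magnesium alkoxide to the triketo ester A7. Its carbanion between two ketones attacks the ester carbonyl (Claisen mode) and closes ring A as the benzoylphloroglucinol A5.
- Merits: ring A, the aroyl group and the prenyl group arrive in one ring-forming event. Ring A needs no protecting groups, the logic follows the biosynthesis, and the way to A5 is probably shorter than the way to 19.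
- Weak points: a 3,5,7-triketo ester is ambident. Aldol closure onto the aryl ketone and reclosure to a pyrone compete with the Claisen mode, and the prenyl group sits on the carbon next to the ester carbonyl, hindering the attack that is wanted. A5 then has three free hydroxyls, and the pyran annulation at C4a must use the C8a oxygen and not the C5 oxygen. The chelated C5 hydroxyl is the less available one, so the desired sense is likely to be preferred, but it is a preference and not a constraint.
- Comparison: alternative 2 is shorter and more atom-economical, and if both selectivities held it would be the better synthesis. The chosen plan sets against it that every position of ring A is fixed by the connectivity of 8 and 4 and by the single free hydroxyl of 13, so no isomer separation is built into the route.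

Alternative 3: The cut is made at C6–C(carbonyl) and at the C7–O bond. The aryne A10 spanning C6 and C7, released by fluoride from the ortho-silylaryl triflate A9, would insert into the carbon–oxygen bond of 3-(methoxymethoxy)benzoic acid A11. The carboxylate oxygen adds to C7, the acyl group migrates to C6, and the ortho-hydroxy ketone A8 results.
- Merits: the hindered ketone is made without a transition metal or a strong base, and the C7 oxygen and the C6 acyl group are set in one step. The C5 acetal polarises the aryne so that the oxygen nucleophile attacks the distal carbon C7, which is the sense needed.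
- Weak points: A9 is a hexasubstituted benzene. It needs bromination, O-silylation, anionic silyl migration and triflation on a ring that already carries the prenyl group and two acetals, so the construction of ring A is lengthened rather than solved. The prenyl group next to the aryne carbon hinders the first addition and offers an ene pathway. A8 also frees the wrong hydroxyl: the pyran needs the C8a oxygen, whose acetal is less labile than the carbonyl-activated C5 acetal, so after full deprotection the C5 versus C8a choice of alternative 2 returns.
- Comparison: as a ketone synthesis it is milder than the organolithium addition of step 10 and would be preferred if 23 could not be formed cleanly. The chosen plan sets against it a much shorter access to the metalation substrate 19, and a pyran that is closed while only one hydroxyl is free.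

Key step: step 4

Assumption: 5 is taken as a catalogue compound, and every compound drawn with a single stereocenter (8, 10, 12, 15, 24) is a racemate whose stereocenter disappears later in the route.

## Steps

Step 1
Reactants: 1 ethyl dibromoacetate; 2 triisopropylsilyl trifluoromethanesulfonate
Product: 4 (triisopropylsilyloxy)ethyne, via lithium ethynolate 3 (not isolated)
Conditions: t-BuLi (4 equiv), THF, −78 → 0 °C; then 2 (2.2 equiv), −78 °C → rt
Reagents that add atoms: none
Why: Two bromine–lithium exchanges convert 1 into an ester dianion that expels LiOEt to give ynolate 3 (ynolate synthesis by cleavage of ester dianions from α,α-dibromo esters); O-silylation of lithium ynolates by bulky silyl electrophiles is the standard entry to siloxyalkynes, and the triisopropylsilyl group disfavours C-silylation and the 1,3-shift to a silylketene. The second equivalent of 2 is consumed by LiOEt.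

Step 2
Reactants: 5 5-methylhex-4-enoic acid
Product: 6 5-methylhex-4-enoyl chloride
Conditions: (COCl)2, DMF (cat.), CH2Cl2, 0 °C → rt; concentrated and used crude
Reagents that add atoms: oxalyl chloride, O=C(Cl)C(=O)Cl
Why: DMF-catalysed conversion of a carboxylic acid into its chloride; the by-products are gases and the isolated trisubstituted alkene is inert at this temperature without a Lewis acid.

Step 3
Reactants: 6 5-methylhex-4-enoyl chloride; 4 (triisopropylsilyloxy)ethyne
Product: 8 4-(3-methylbut-2-enyl)-3-(triisopropylsilyloxy)cyclobut-2-en-1-one (racemic), via prenylketene 7 (not isolated)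
Conditions: Et3N, THF, 0 °C → rt, slow addition of 6
Reagents that add atoms: none
Why: Dehydrochlorination gives aldoketene 7, which the electron-rich ynol ether captures in a [2+2] cycloaddition (ketene–siloxyalkyne cycloaddition to 3-siloxycyclobutenones); the unsubstituted, nucleophilic alkyne carbon bonds to the ketene carbonyl carbon, so the silyloxy group ends on C3 and the prenyl-bearing carbon on C4. Slow addition keeps 7 dilute and limits its dimerisation.

Step 4
Reactants: 8 4-(3-methylbut-2-enyl)-3-(triisopropylsilyloxy)cyclobut-2-en-1-one; 4 (triisopropylsilyloxy)ethyne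
Product: 13 2-(3-methylbut-2-enyl)-3,5-bis(triisopropylsilyloxy)phenol, via siloxy vinylketene 9 (not isolated), via vinylcyclobutenone 10 (not isolated), via dienylketene 11 (not isolated), via cyclohexadienone 12 (not isolated)
Conditions: 4 (1.5 equiv), toluene, 80 → 110 °C
Reagents that add atoms: none
Why: Heating opens 8 by 4π electrocyclic ring opening, the prenyl group rotating outward, to siloxy vinylketene 9; the polarised ynol ether 4 then adds across the ketene C=C bond in a [2+2] cycloaddition in which its unsubstituted, nucleophilic carbon bonds to the ketene carbonyl carbon, giving vinylcyclobutenone 10 and with it the C4a–C8a and C5–C6 bonds. A second, reversible 4π opening gives dienylketene 11, whose 6π electrocyclisation forms the C8–C8a bond and closes ring A as cyclohexadienone 12, and enolisation gives phenol 13. The closest known reaction type is the Danheiser benzannulation of cyclobutenones with siloxyalkynes to resorcinol derivatives; here the cyclobutenone carries a further siloxy group on C3, which becomes the C7 silyl ether. Ring A is thus closed by a thermal disrotatory 6π electrocyclisation of a ketene-terminated triene. No stereocenter is formed. The one selectivity needed is the orientation of 4 in the [2+2] step, and it is secured by the polarisation of the alkyne by its oxygen and of the ketene by its carbonyl, which places the three oxygens on alternate ring carbons and leaves the ketene-derived hydroxyl, flanked by the prenyl carbon and a C–H, as the only free phenol. Only the 3E isomer of 11 can cyclise, but the opening of 10 is reversible, so the other isomer returns to 10 and is funnelled through the productive one. Outward rotation of the prenyl group in the first opening also holds its double bond away from the ketene and so disfavours an internal [2+2] reaction.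

Step 5
Reactants: 13 2-(3-methylbut-2-enyl)-3,5-bis(triisopropylsilyloxy)phenol; 14 3-methylbut-2-enal
Product: 17 2,2-dimethyl-8-(3-methylbut-2-enyl)-5,7-bis(triisopropylsilyloxy)-2H-chromene, via benzodioxaborin 15 (not isolated), via ortho-quinone methide 16 (not isolated)
Conditions: PhB(OH)2, AcOH (cat.), toluene, reflux, Dean–Stark
Reagents that add atoms: none
Why: Phenylboronic acid ties the phenol oxygen and the aldehyde together and delivers the aldehyde carbon to the only free ortho position C4a, giving 15; on heating 15 loses the boronic acid unit to give ortho-quinone methide 16, which closes by oxa-6π electrocyclisation (boronic acid-mediated chromene annulation of phenols with enals). Regiochemistry is fixed because 13 has one free hydroxyl and one free ortho carbon, and the weakly acidic medium spares silyl ethers and prenyl group.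

Step 6
Reactants: 17 2,2-dimethyl-8-(3-methylbut-2-enyl)-5,7-bis(triisopropylsilyloxy)-2H-chromene
Product: 18 2,2-dimethyl-8-(3-methylbut-2-enyl)-2H-chromene-5,7-diol
Conditions: Bu4NF, AcOH, THF, 0 °C
Reagents that add atoms: none
Why: Fluoride-induced cleavage of aryl silyl ethers, fast because phenoxide leaves silicon readily; AcOH buffers the phenoxides so that the electron-rich diphenol is not exposed to base and air together, and the alkenes are inert.

Step 7
Reactants: 18 2,2-dimethyl-8-(3-methylbut-2-enyl)-2H-chromene-5,7-diol
Product: 19 5,7-bis(methoxymethoxy)-2,2-dimethyl-8-(3-methylbut-2-enyl)-2H-chromene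
Conditions: MOMCl, i-Pr2NEt, CH2Cl2, 0 °C → rt
Reagents that add atoms: chloromethyl methyl ether, COCCl
Why: O-Alkylation of phenols with an α-chloro ether under amine base (methoxymethyl ether formation); the acetals are chosen because they direct the lithiation of step 10 strongly and are stable to alkyllithiums.

Step 8
Reactants: 20 methyl 3-hydroxybenzoate
Product: 21 methyl 3-(methoxymethoxy)benzoate
Conditions: MOMCl, i-Pr2NEt, CH2Cl2, 0 °C → rt
Reagents that add atoms: chloromethyl methyl ether, COCCl
Why: The same methoxymethyl ether formation on the ring-B phenol; the ester is untouched by the amine base.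

Step 9
Reactants: 21 methyl 3-(methoxymethoxy)benzoate
Product: 22 N-methoxy-3-(methoxymethoxy)-N-methylbenzamide
Conditions: MeNH(OMe)·HCl, i-PrMgCl, THF, −20 → 0 °C
Reagents that add atoms: N,O-dimethylhydroxylamine hydrochloride, CNOC.Cl
Why: The chloromagnesium amide formed in the flask from the hydroxylamine salt and i-PrMgCl converts a methyl ester directly into the Weinreb amide (ester aminolysis by a magnesium amide); the aryl acetal is stable to the basic medium.

Step 10
Reactants: 19 5,7-bis(methoxymethoxy)-2,2-dimethyl-8-(3-methylbut-2-enyl)-2H-chromene; 22 N-methoxy-3-(methoxymethoxy)-N-methylbenzamide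
Product: 25 [5,7-bis(methoxymethoxy)-2,2-dimethyl-8-(3-methylbut-2-enyl)-2H-chromen-6-yl][3-(methoxymethoxy)phenyl]methanone, via aryllithium 23 (not isolated), via tetrahedral lithium adduct 24 (not isolated)
Conditions: n-BuLi, THF, 0 °C; then 22, −78 → 0 °C; aq. NH4Cl
Reagents that add atoms: none
Why: Directed ortho-metalation: C6–H is the only aromatic hydrogen of 19 and is flanked by two coordinating acetal oxygens, so n-BuLi gives 23 without a regiochemical choice. Addition of 23 to Weinreb amide 22 stops at the chelated adduct 24, which releases the ketone only on work-up (Weinreb ketone synthesis), so no tertiary alcohol can form.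

Step 11
Reactants: 25 [5,7-bis(methoxymethoxy)-2,2-dimethyl-8-(3-methylbut-2-enyl)-2H-chromen-6-yl][3-(methoxymethoxy)phenyl]methanone
Product: 26 [5,7-dihydroxy-2,2-dimethyl-8-(3-methylbut-2-enyl)-2H-chromen-6-yl](3-hydroxyphenyl)methanone (target)
Conditions: 3 M aq. HCl, MeOH, rt → 40 °C
Reagents that add atoms: none
Why: Acid-catalysed transacetalisation of the three methoxymethyl ethers to methanol; the two ethers ortho to the ketone are activated by hydrogen bonding of the emerging phenols to the carbonyl. Dilute acid at or slightly above room temperature is the usual window in which ortho-prenyl phenols and 2,2-dimethylchromenes survive this deprotection.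

## Compound list

1 | ethyl dibromoacetate | CCOC(=O)C(Br)Br | starting material
2 | triisopropylsilyl trifluoromethanesulfonate | CC(C)[Si](OS(=O)(=O)C(F)(F)F)(C(C)C)C(C)C | starting material
3 | lithium ethynolate | [Li+].[O-]C#C | intermediate
4 | (triisopropylsilyloxy)ethyne | C#CO[Si](C(C)C)(C(C)C)C(C)C | intermediate
5 | 5-methylhex-4-enoic acid | CC(C)=CCCC(=O)O | starting material
6 | 5-methylhex-4-enoyl chloride | CC(C)=CCCC(=O)Cl | intermediate
7 | 5-methylhexa-1,4-dien-1-one (prenylketene) | CC(C)=CCC=C=O | intermediate
8 | 4-(3-methylbut-2-enyl)-3-(triisopropylsilyloxy)cyclobut-2-en-1-one (racemic) | O=C1C=C(O[Si](C(C)C)(C(C)C)C(C)C)C1CC=C(C)C | intermediate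
9 | (3Z)-7-methyl-3-(triisopropylsilyloxy)octa-1,3,6-trien-1-one | O=C=C/C(O[Si](C(C)C)(C(C)C)C(C)C)=C/CC=C(C)C | intermediate
10 | 4-[(1Z)-5-methyl-1-(triisopropylsilyloxy)hexa-1,4-dien-1-yl]-3-(triisopropylsilyloxy)cyclobut-2-en-1-one (racemic) | O=C1C=C(O[Si](C(C)C)(C(C)C)C(C)C)C1/C(O[Si](C(C)C)(C(C)C)C(C)C)=C/CC=C(C)C | intermediate
11 | (3E,5Z)-9-methyl-3,5-bis(triisopropylsilyloxy)deca-1,3,5,8-tetraen-1-one (productive isomer) | O=C=C/C(O[Si](C(C)C)(C(C)C)C(C)C)=C\C(O[Si](C(C)C)(C(C)C)C(C)C)=C\CC=C(C)C | intermediate
12 | 6-(3-methylbut-2-enyl)-3,5-bis(triisopropylsilyloxy)cyclohexa-2,4-dien-1-one (racemic) | O=C1C=C(O[Si](C(C)C)(C(C)C)C(C)C)C=C(O[Si](C(C)C)(C(C)C)C(C)C)C1CC=C(C)C | intermediate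
13 | 2-(3-methylbut-2-enyl)-3,5-bis(triisopropylsilyloxy)phenol | CC(C)=CCc1c(O)cc(O[Si](C(C)C)(C(C)C)C(C)C)cc1O[Si](C(C)C)(C(C)C)C(C)C | intermediate
14 | 3-methylbut-2-enal | CC(C)=CC=O | starting material
15 | 4-(2-methylprop-1-enyl)-8-(3-methylbut-2-enyl)-2-phenyl-5,7-bis(triisopropylsilyloxy)-4H-1,3,2-benzodioxaborinine (racemic) | CC(C)=CCc1c(O[Si](C(C)C)(C(C)C)C(C)C)cc(O[Si](C(C)C)(C(C)C)C(C)C)c2c1OB(c1ccccc1)OC2C=C(C)C | intermediate
16 | (6Z)-6-(3-methylbut-2-enylidene)-2-(3-methylbut-2-enyl)-3,5-bis(triisopropylsilyloxy)cyclohexa-2,4-dien-1-one | O=C1C(CC=C(C)C)=C(O[Si](C(C)C)(C(C)C)C(C)C)C=C(O[Si](C(C)C)(C(C)C)C(C)C)/C1=C/C=C(C)C | intermediate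
17 | 2,2-dimethyl-8-(3-methylbut-2-enyl)-5,7-bis(triisopropylsilyloxy)-2H-chromene | CC(C)=CCc1c(O[Si](C(C)C)(C(C)C)C(C)C)cc(O[Si](C(C)C)(C(C)C)C(C)C)c2c1OC(C)(C)C=C2 | intermediate
18 | 2,2-dimethyl-8-(3-methylbut-2-enyl)-2H-chromene-5,7-diol | CC(C)=CCc1c(O)cc(O)c2c1OC(C)(C)C=C2 | intermediate
19 | 5,7-bis(methoxymethoxy)-2,2-dimethyl-8-(3-methylbut-2-enyl)-2H-chromene | CC(C)=CCc1c(OCOC)cc(OCOC)c2c1OC(C)(C)C=C2 | intermediate
20 | methyl 3-hydroxybenzoate | COC(=O)c1cccc(O)c1 | starting material
21 | methyl 3-(methoxymethoxy)benzoate | COCOc1cccc(C(=O)OC)c1 | intermediate
22 | N-methoxy-3-(methoxymethoxy)-N-methylbenzamide | COCOc1cccc(C(=O)N(C)OC)c1 | intermediate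
23 | [5,7-bis(methoxymethoxy)-2,2-dimethyl-8-(3-methylbut-2-enyl)-2H-chromen-6-yl]lithium | CC(C)=CCc1c(OCOC)c([Li])c(OCOC)c2c1OC(C)(C)C=C2 | intermediate
24 | lithium [5,7-bis(methoxymethoxy)-2,2-dimethyl-8-(3-methylbut-2-enyl)-2H-chromen-6-yl][methoxy(methyl)amino][3-(methoxymethoxy)phenyl]methanolate (racemic) | CC(C)=CCc1c(OCOC)c(C(O[Li])(N(C)OC)c2cccc(OCOC)c2)c(OCOC)c2c1OC(C)(C)C=C2 | intermediate
25 | [5,7-bis(methoxymethoxy)-2,2-dimethyl-8-(3-methylbut-2-enyl)-2H-chromen-6-yl][3-(methoxymethoxy)phenyl]methanone | CC(C)=CCc1c(OCOC)c(C(=O)c2cccc(OCOC)c2)c(OCOC)c2c1OC(C)(C)C=C2 | intermediate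
26 | [5,7-dihydroxy-2,2-dimethyl-8-(3-methylbut-2-enyl)-2H-chromen-6-yl](3-hydroxyphenyl)methanone | CC(C)=CCc1c(O)c(C(=O)c2cccc(O)c2)c(O)c2c1OC(C)(C)C=C2 | target

## Step count and least certain steps

Total: 11 steps. Longest linear sequence: 8 steps (5 → 6 → 8 → 13 → 17 → 18 → 19 → 25 → 26, steps 2, 3, 4, 5, 6, 7, 10 and 11).

Step 4 (key step). Several things may go wrong:
- The product phenol 13 may be O-acylated by vinylketene 9, or 9 may dimerise.
- After inward rotation, 9 may be captured by its own prenyl double bond.
- Direct [4+2] addition of 4 to 9 would compete with the [2+2] mode and would place the prenyl group para to the hydroxyl.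
- 4 may undergo a thermal 1,3-silyl shift to a silylketene before it is consumed.
- The extra donor on C3 may slow the ring opening of 8.

The fallback gives up the annulation and reaches 13 by differentiating a preformed ring; it sets out from 2 and returns at 13. Phloroglucinol is C-prenylated with prenyl bromide and aqueous KOH to 2-(3-methylbut-2-enyl)benzene-1,3,5-triol F1. F1 is then silylated with two equivalents of 2 and 2,6-lutidine in CH2Cl2 at −78 °C. The hydroxyl para to the prenyl group reacts first and the two hindered flanking hydroxyls are equivalent, so the second silyl group gives 13, which is separated from under- and over-silylated material.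

Step 1. Three things may go wrong:
- Deprotonation of the acidic C–H of 1 may compete with bromine–lithium exchange and divert the sequence to bromo- or dimetalated ynolates.
- Ynolate 3 may be silylated on carbon.
- The volatile 4 may be lost on isolation or be hard to separate from the inert silyl ether of ethanol.

The fallback generates 3 by a ring fragmentation instead of an ester dianion; it sets out from 2 and returns at 4. Purchased 3-phenylisoxazole is lithiated at C5 with n-BuLi in THF at −78 °C to 5-lithio-3-phenylisoxazole F2. On warming, F2 fragments into benzonitrile and 3, the known base-induced cleavage of 5-metalated isoxazoles to a nitrile and an ynolate. Silylation with 2 then gives 4, with no alkoxide competing for the silyl triflate.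

Step 5. Three things may go wrong:
- Steric shielding of C4a by the neighbouring C5 silyl ether may slow the ortho-hydroxyalkylation that leads to 15.
- The prenyl group may cyclise onto the free hydroxyl under acid and heat.
- A silyl ether may be lost by protodesilylation.

The fallback builds the pyran by a sigmatropic route; it sets out from 13 and returns at 17. 13 is O-alkylated with 3-chloro-3-methylbut-1-yne (K2CO3, KI, CuI cat., acetone) to 1-[(2-methylbut-3-yn-2-yl)oxy]-2-(3-methylbut-2-enyl)-3,5-bis(triisopropylsilyloxy)benzene F3. Heating F3 in N,N-diethylaniline brings about aromatic propargyl Claisen rearrangement to the free ortho carbon, 1,5-hydrogen shift to the same ortho-quinone methide 16 and oxa-6π closure to 17.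

Step 10. Two things may go wrong:
- Lateral deprotonation of the benzylic and allylic CH2 of the prenyl group may compete with ring metalation.
- Addition of the di-ortho-substituted aryllithium 23 to amide 22 may be slow, leaving time for base-induced loss of formaldehyde from the N-methoxy amide.

The fallback replaces acylation by addition to an aldehyde followed by oxidation; it sets out from 19 and 22 and returns at 25. 22 is reduced with i-Bu2AlH in THF at −78 °C to 3-(methoxymethoxy)benzaldehyde F4. 23, made from 19 as before, is added to the much more electrophilic F4 to give [5,7-bis(methoxymethoxy)-2,2-dimethyl-8-(3-methylbut-2-enyl)-2H-chromen-6-yl][3-(methoxymethoxy)phenyl]methanol F5. F5 is oxidised with Dess–Martin periodinane to 25.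

Step 11. Two things may go wrong while the slow, unchelated ring-B acetal is being cleaved:
- The C8 prenyl group may cyclise onto the C7 hydroxyl under acid (chroman formation).
- HCl or methanol may add to the chromene double bond.

The fallback changes the protecting groups to 1-ethoxyethyl ethers, which direct lithiation equally but fall off with a pyridinium salt; it sets out from 18 and 20 and returns at 26. 18 with ethyl vinyl ether and pyridinium p-toluenesulfonate gives 5,7-bis(1-ethoxyethoxy)-2,2-dimethyl-8-(3-methylbut-2-enyl)-2H-chromene F6. 20 is protected in the same way to methyl 3-(1-ethoxyethoxy)benzoate F7 and converted as in step 9 into 3-(1-ethoxyethoxy)-N-methoxy-N-methylbenzamide F8. Lithiation of F6 with n-BuLi gives [5,7-bis(1-ethoxyethoxy)-2,2-dimethyl-8-(3-methylbut-2-enyl)-2H-chromen-6-yl]lithium F9. Acylation of F9 with F8 as in step 10 gives [5,7-bis(1-ethoxyethoxy)-2,2-dimethyl-8-(3-methylbut-2-enyl)-2H-chromen-6-yl][3-(1-ethoxyethoxy)phenyl]methanone F10, a mixture of acetal diastereomers. Pyridinium p-toluenesulfonate in methanol at room temperature then releases 26.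

## Further compounds

F1 | step 4 | 2-(3-methylbut-2-enyl)benzene-1,3,5-triol | CC(C)=CCc1c(O)cc(O)cc1O
F2 | step 1 | 5-lithio-3-phenylisoxazole | [Li]c1cc(-c2ccccc2)no1
F3 | step 5 | 1-[(2-methylbut-3-yn-2-yl)oxy]-2-(3-methylbut-2-enyl)-3,5-bis(triisopropylsilyloxy)benzene | CC(C)=CCc1c(OC(C)(C)C#C)cc(O[Si](C(C)C)(C(C)C)C(C)C)cc1O[Si](C(C)C)(C(C)C)C(C)C
F4 | step 10 | 3-(methoxymethoxy)benzaldehyde | COCOc1cccc(C=O)c1
F5 | step 10 | [5,7-bis(methoxymethoxy)-2,2-dimethyl-8-(3-methylbut-2-enyl)-2H-chromen-6-yl][3-(methoxymethoxy)phenyl]methanol (racemic) | CC(C)=CCc1c(OCOC)c(C(O)c2cccc(OCOC)c2)c(OCOC)c2c1OC(C)(C)C=C2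
F6 | step 11 | 5,7-bis(1-ethoxyethoxy)-2,2-dimethyl-8-(3-methylbut-2-enyl)-2H-chromene (acetal centers undefined, mixture of diastereomers) | CC(C)=CCc1c(OC(C)OCC)cc(OC(C)OCC)c2c1OC(C)(C)C=C2
F7 | step 11 | methyl 3-(1-ethoxyethoxy)benzoate (racemic) | CCOC(C)Oc1cccc(C(=O)OC)c1
F8 | step 11 | 3-(1-ethoxyethoxy)-N-methoxy-N-methylbenzamide (racemic) | CCOC(C)Oc1cccc(C(=O)N(C)OC)c1
F9 | step 11 | [5,7-bis(1-ethoxyethoxy)-2,2-dimethyl-8-(3-methylbut-2-enyl)-2H-chromen-6-yl]lithium (mixture of diastereomers) | CC(C)=CCc1c(OC(C)OCC)c([Li])c(OC(C)OCC)c2c1OC(C)(C)C=C2
F10 | step 11 | [5,7-bis(1-ethoxyethoxy)-2,2-dimethyl-8-(3-methylbut-2-enyl)-2H-chromen-6-yl][3-(1-ethoxyethoxy)phenyl]methanone (mixture of diastereomers) | CC(C)=CCc1c(OC(C)OCC)c(C(=O)c2cccc(OC(C)OCC)c2)c(OC(C)OCC)c2c1OC(C)(C)C=C2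
A1 | alternative 1 | [5,7-bis(methoxymethoxy)-2,2-dimethyl-8-(3-methylbut-2-enyl)-2H-chromen-6-yl][3-(methoxymethoxy)phenyl]methanone | CC(C)=CCc1c(OCOC)c(C(=O)c2cccc(OCOC)c2)c(OCOC)c2c1OC(C)(C)C=C2
A2 | alternative 1 | 6-iodo-5,7-bis(methoxymethoxy)-2,2-dimethyl-8-(3-methylbut-2-enyl)-2H-chromene | CC(C)=CCc1c(OCOC)c(I)c(OCOC)c2c1OC(C)(C)C=C2
A3 | alternative 1 | [3-(methoxymethoxy)phenyl]boronic acid | COCOc1cccc(B(O)O)c1
A4 | alternative 1 | carbon monoxide | [C-]#[O+]
A5 | alternative 2 | [3-(methoxymethoxy)phenyl][2,4,6-trihydroxy-3-(3-methylbut-2-enyl)phenyl]methanone | CC(C)=CCc1c(O)cc(O)c(C(=O)c2cccc(OCOC)c2)c1O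
A6 | alternative 2 | 4-hydroxy-6-{2-[3-(methoxymethoxy)phenyl]-2-oxoethyl}-3-(3-methylbut-2-enyl)-2H-pyran-2-one | CC(C)=CCc1c(O)cc(CC(=O)c2cccc(OCOC)c2)oc1=O
A7 | alternative 2 | methyl 7-[3-(methoxymethoxy)phenyl]-2-(3-methylbut-2-enyl)-3,5,7-trioxoheptanoate | COC(=O)C(CC=C(C)C)C(=O)CC(=O)CC(=O)c1cccc(OCOC)c1
A8 | alternative 3 | [2-hydroxy-4,6-bis(methoxymethoxy)-3-(3-methylbut-2-enyl)phenyl][3-(methoxymethoxy)phenyl]methanone | CC(C)=CCc1c(OCOC)cc(OCOC)c(C(=O)c2cccc(OCOC)c2)c1O
A9 | alternative 3 | 3,5-bis(methoxymethoxy)-2-(3-methylbut-2-enyl)-6-(trimethylsilyl)phenyl trifluoromethanesulfonate | CC(C)=CCc1c(OCOC)cc(OCOC)c([Si](C)(C)C)c1OS(=O)(=O)C(F)(F)F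
A10 | alternative 3 | 1,2-didehydro-3,5-bis(methoxymethoxy)-6-(3-methylbut-2-enyl)benzene | CC(C)=CCC1=C(OCOC)C=C(OCOC)C#C1
A11 | alternative 3 | 3-(methoxymethoxy)benzoic acid | COCOc1cccc(C(=O)O)c1
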